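**Strategy.** 
Ring A is cut away from the isoflavone: the four bonds C8–C8a, C7–C8, C5–C6 and C4a–C5 are all made in one photochemical benzannulation of a 5-aryl-2-(diazoacetyl)-4-pyranone with (triisopropylsilyloxy)acetylene. The step exploits the resorcinol pattern of ring A, a free C5 hydroxyl beside C4a and an oxygen at C7, which maps onto a ketene carbon and the oxygenated carbon of an ynol ether, and the non-aromatic C8a=C4a enol-ether bond of ring C, which takes part in the closure at no cost. The precursor carries the finished ring B, masked only by silyl groups, on a kojic acid-derived pyranone, so one fluoride treatment ends the synthesis.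

Key step: step 13

Remark: (triisopropylsilyloxy)acetylene is treated as a reagent in hand (silyl ynol ethers of this kind are made by O-silylation of a lithium ynolate with i-Pr3SiOTf), and diazomethane is used as a freshly made ethereal solution; neither preparation is counted as a step.

Notation: Ar = 2-(tert-butyldimethylsilyloxy)-4,5-dimethoxy-3-[3-methyl-3-(triethylsilyloxy)butyl]phenyl.

**Route**

Step 1
Reactants: 1 3,4-dimethoxyphenol
Product: 2 3,4-dimethoxyphenyl N,N-diethylcarbamate
Conditions: Et2NCOCl, K2CO3, MeCN, reflux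
Reagents that add atoms: N,N-diethylcarbamoyl chloride, CCN(CC)C(Cl)=O
Why: O-Carbamoylation of the phenoxide (acyl substitution at the carbamoyl chloride) is routine and installs the strongest oxygen-based directing group for the ortho-metalation that follows.

Step 2
Reactants: 2 3,4-dimethoxyphenyl N,N-diethylcarbamate; 3 prenyl bromide (1-bromo-3-methylbut-2-ene)
Product: 5 3,4-dimethoxy-2-(3-methylbut-2-en-1-yl)phenyl N,N-diethylcarbamate, via aryllithium 4 (not isolated)
Conditions: s-BuLi, TMEDA, THF, −78 °C; then CuBr·SMe2 (10 mol %), prenyl bromide, −78 → −40 °C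
Reagents that add atoms: none
Why: Directed ortho-metalation removes the proton at C2, the one position flanked by the carbamate and a methoxy group, and the aryllithium is then alkylated at the primary carbon of prenyl bromide under copper catalysis at a temperature low enough that the anionic Fries rearrangement of the carbamate does not start.

Step 3
Reactants: 5 3,4-dimethoxy-2-(3-methylbut-2-en-1-yl)phenyl N,N-diethylcarbamate
Product: 6 2-(3-hydroxy-3-methylbutyl)-3,4-dimethoxyphenyl N,N-diethylcarbamate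
Conditions: Co(acac)2 (20 mol %), PhSiH3, O2 (1 atm), THF, rt
Reagents that add atoms: dioxygen, O=O
Why: In this Mukaiyama hydration, hydrogen-atom transfer from a cobalt hydride to the trisubstituted alkene gives the tertiary radical, which is trapped by O2 and reduced by the silane, so the hydroxyl should end on the dimethyl-substituted carbon (Markovnikov) without any acid.

Step 4
Reactants: 6 2-(3-hydroxy-3-methylbutyl)-3,4-dimethoxyphenyl N,N-diethylcarbamate
Product: 7 3,4-dimethoxy-2-[3-methyl-3-(triethylsilyloxy)butyl]phenyl N,N-diethylcarbamate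
Conditions: Et3SiOTf, 2,6-lutidine, CH2Cl2, −78 → 0 °C
Reagents that add atoms: triethylsilyl trifluoromethanesulfonate, CC[Si](CC)(CC)OS(=O)(=O)C(F)(F)F
Why: Silylation with a silyl triflate and a hindered pyridine base is the standard way to cap a tertiary alcohol, and the triethylsilyl ether should survive hydride, mild base, palladium and acylation conditions yet fall to fluoride at the end.

Step 5
Reactants: 7 3,4-dimethoxy-2-[3-methyl-3-(triethylsilyloxy)butyl]phenyl N,N-diethylcarbamate
Product: 8 3,4-dimethoxy-2-[3-methyl-3-(triethylsilyloxy)butyl]phenol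
Conditions: LiAlH4, THF, 0 °C → reflux; aqueous work-up
Reagents that add atoms: none
Why: Hydride reduction of the aryl carbamate (acyl substitution with loss of the phenoxide, then reduction of the formamide to the amine) frees the phenol while leaving the silyl ether and the methyl ethers alone.

Step 6
Reactants: 8 3,4-dimethoxy-2-[3-methyl-3-(triethylsilyloxy)butyl]phenol
Product: 9 6-bromo-3,4-dimethoxy-2-[3-methyl-3-(triethylsilyloxy)butyl]phenol
Conditions: NBS (1.0 equiv), CH2Cl2, −20 → 0 °C
Reagents that add atoms: N-bromosuccinimide, O=C1CCC(=O)N1Br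
Why: Electrophilic aromatic bromination is steered by the free hydroxyl, whose para position carries a methoxy group, to its only open ortho position C6 (also para to the C3 methoxy group), so the halogen marks the carbon that becomes C1' of ring B.

Step 7
Reactants: 9 6-bromo-3,4-dimethoxy-2-[3-methyl-3-(triethylsilyloxy)butyl]phenol
Product: 10 1-bromo-2-(tert-butyldimethylsilyloxy)-4,5-dimethoxy-3-[3-methyl-3-(triethylsilyloxy)butyl]benzene
Conditions: t-BuMe2SiCl, imidazole, DMF, rt → 40 °C
Reagents that add atoms: tert-butyldimethylsilyl chloride, CC(C)(C)[Si](C)(C)Cl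
Why: Imidazole-promoted O-silylation of a phenol is routine, and a silyl ether flanked by two ortho substituents is chosen for the 2'-oxygen because it resists the mild base of the coupling steps and lets all three protecting groups leave in one fluoride step, so the isoflavone never meets hydrogen over palladium.

Step 8
Reactants: 10 1-bromo-2-(tert-butyldimethylsilyloxy)-4,5-dimethoxy-3-[3-methyl-3-(triethylsilyloxy)butyl]benzene
Product: 11 2-Ar-4,4,5,5-tetramethyl-1,3,2-dioxaborolane
Conditions: Pd(dppf)Cl2 (5 mol %), B2pin2, KOAc, 1,4-dioxane, 90 °C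
Reagents that add atoms: bis(pinacolato)diboron, CC1(C)OB(OC1(C)C)B1OC(C)(C)C(C)(C)O1
Why: Miyaura borylation (oxidative addition to zerovalent palladium, acetate-assisted transmetalation with the diboron, reductive elimination) gives the pinacol boronate without an aryllithium, which would suffer silyl migration from oxygen to carbon.

Step 9
Reactants: 12 kojic acid
Product: 13 6-(hydroxymethyl)-4-oxo-4H-pyran-3-yl trifluoromethanesulfonate
Conditions: PhNTf2, Et3N, DMF, 0 °C → rt
Reagents that add atoms: N-phenylbis(trifluoromethanesulfonimide), O=S(=O)(N(c1ccccc1)S(=O)(=O)C(F)(F)F)C(F)(F)F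
Why: The enolic 5-hydroxyl of kojic acid is far more acidic than the primary alcohol, so only its ammonium salt is sulfonylated by the mild triflyl donor (chemoselective O-triflation).

Step 10
Reactants: 11 2-Ar-4,4,5,5-tetramethyl-1,3,2-dioxaborolane; 13 6-(hydroxymethyl)-4-oxo-4H-pyran-3-yl trifluoromethanesulfonate
Product: 14 5-Ar-2-(hydroxymethyl)-4H-pyran-4-one
Conditions: Pd(dppf)Cl2 (5 mol %), K3PO4, 1,4-dioxane/H2O (10:1), 70 °C
Reagents that add atoms: none
Why: In this Suzuki–Miyaura coupling the triflate sits on the α-carbon of a cross-conjugated enone and adds readily to zerovalent palladium, the boronate has only one ortho substituent, and the phosphate base should spare the pyranone, the free primary alcohol and both silyl ethers.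

Step 11
Reactants: 14 5-Ar-2-(hydroxymethyl)-4H-pyran-4-one
Product: 16 5-Ar-4-oxo-4H-pyran-2-carboxylic acid, via aldehyde 15 (not isolated)
Conditions: TEMPO (20 mol %), PhI(OAc)2 (2.2 equiv), MeCN/H2O (1:1), rt
Reagents that add atoms: water, O
Why: TEMPO-catalysed oxidation with PhI(OAc)2 as terminal oxidant in aqueous acetonitrile takes the primary alcohol through the aldehyde hydrate to the carboxylic acid in one flask under near-neutral conditions that should leave the fully protected ring B and the silyl ethers untouched.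

Step 12
Reactants: 16 5-Ar-4-oxo-4H-pyran-2-carboxylic acid
Product: 18 5-Ar-2-(diazoacetyl)-4H-pyran-4-one, via acid chloride 17 (not isolated)
Conditions: 1-chloro-N,N,2-trimethylprop-1-en-1-amine, CH2Cl2, 0 °C → rt; then CH2N2 (3 equiv), Et2O, 0 °C
Reagents that add atoms: diazomethane, C=[N+]=[N-]
Why: The α-chloroenamine turns the acid into the acid chloride without releasing HCl (so the silyl ethers are safe), and C-acylation of diazomethane with loss of HCl to a second equivalent gives the diazo ketone, as in the first stage of an Arndt–Eistert sequence.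

Step 13
Reactants: 18 5-Ar-2-(diazoacetyl)-4H-pyran-4-one; 19 (triisopropylsilyloxy)acetylene
Product: 24 2'-(tert-butyldimethylsilyloxy)-5-hydroxy-4',5'-dimethoxy-3'-[3-methyl-3-(triethylsilyloxy)butyl]-7-(triisopropylsilyloxy)isoflavone, via pyranonylketene 20 (not isolated), via siloxycyclobutenone 21 (not isolated), via dienylketene 22 (not isolated), via cyclohexadienone tautomer 23 (not isolated)
Conditions: 19 (2 equiv), ClCH2CH2Cl (0.02 M, degassed), hν (365 nm, Pyrex), rt; then 80 °C in the dark
Reagents that add atoms: none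
Why: Light near 365 nm should be absorbed by the diazo ketone and not by the aryl-pyranone, nitrogen is lost, and in the Wolff rearrangement the pyranone carbon C8a shifts from the acyl carbon to the diazo carbon C8, giving ketene 20 whose ketene carbon is the future C5. The ynol ether 19 attacks this carbon with its electron-rich CH terminus, so the [2+2] cycloaddition gives cyclobutenone 21 with C5–C6 and C7–C8 in place and the silyloxy group on C7; at 80 °C 21 opens by four-electron conrotatory ring opening to dienylketene 22, which closes from C5 onto C4a by six-electron disrotatory electrocyclisation and enolises from 23 to the phenol 24. The closest known reaction type is the photochemical variant of the Danheiser benzannulation of unsaturated α-diazo ketones with siloxyalkynes; a 4-pyranone has not served as the unsaturated unit, which is why the risk of the route sits here. Ring A is closed in the 6π electrocyclisation, a thermally allowed pericyclic closure that uses the C8a=C4a enol-ether bond of ring C and therefore costs no aromatic stabilisation. No stereocentre survives, since C8 of 21 and C4a of 23 become aromatic carbons. The step needs chemoselective excitation (set by the wavelength), one regiochemistry of cycloaddition (set by the polarity of the ynol ether) and one site of closure (C4a is the only carbon within reach, the other neighbour of C8a being the ring oxygen); the 5-hydroxyl is delivered free but chelated to the C4 carbonyl while the C7 oxygen stays silylated.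

Step 14
Reactants: 24 2'-(tert-butyldimethylsilyloxy)-5-hydroxy-4',5'-dimethoxy-3'-[3-methyl-3-(triethylsilyloxy)butyl]-7-(triisopropylsilyloxy)isoflavone
Product: 25 5,7-dihydroxy-3-[2-hydroxy-3-(3-hydroxy-3-methylbutyl)-4,5-dimethoxyphenyl]-4H-chromen-4-one
Conditions: Bu4NF (5 equiv), THF, 0 °C → rt; aq NH4Cl
Reagents that add atoms: none
Why: Fluoride should cleave the two aryl silyl ethers and the tertiary triethylsilyl ether through pentacoordinate silicon (desilylation), and because no acid is used the free 2'-hydroxyl cannot close onto the tertiary alcohol to form a dimethylchroman.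

**Compound list**

1 | 3,4-dimethoxyphenol | COc1ccc(O)cc1OC | starting material
2 | 3,4-dimethoxyphenyl N,N-diethylcarbamate | CCN(CC)C(=O)Oc1ccc(OC)c(OC)c1 | intermediate
3 | prenyl bromide (1-bromo-3-methylbut-2-ene) | CC(C)=CCBr | starting material
4 | [6-(diethylcarbamoyloxy)-2,3-dimethoxyphenyl]lithium | [Li]c1c(OC(=O)N(CC)CC)ccc(OC)c1OC | intermediate
5 | 3,4-dimethoxy-2-(3-methylbut-2-en-1-yl)phenyl N,N-diethylcarbamate | CCN(CC)C(=O)Oc1ccc(OC)c(OC)c1CC=C(C)C | intermediate
6 | 2-(3-hydroxy-3-methylbutyl)-3,4-dimethoxyphenyl N,N-diethylcarbamate | CCN(CC)C(=O)Oc1ccc(OC)c(OC)c1CCC(C)(C)O | intermediate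
7 | 3,4-dimethoxy-2-[3-methyl-3-(triethylsilyloxy)butyl]phenyl N,N-diethylcarbamate | CCN(CC)C(=O)Oc1ccc(OC)c(OC)c1CCC(C)(C)O[Si](CC)(CC)CC | intermediate
8 | 3,4-dimethoxy-2-[3-methyl-3-(triethylsilyloxy)butyl]phenol | COc1ccc(O)c(CCC(C)(C)O[Si](CC)(CC)CC)c1OC | intermediate
9 | 6-bromo-3,4-dimethoxy-2-[3-methyl-3-(triethylsilyloxy)butyl]phenol | COc1cc(Br)c(O)c(CCC(C)(C)O[Si](CC)(CC)CC)c1OC | intermediate
10 | 1-bromo-2-(tert-butyldimethylsilyloxy)-4,5-dimethoxy-3-[3-methyl-3-(triethylsilyloxy)butyl]benzene | COc1cc(Br)c(O[Si](C)(C)C(C)(C)C)c(CCC(C)(C)O[Si](CC)(CC)CC)c1OC | intermediate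
11 | 2-{2-(tert-butyldimethylsilyloxy)-4,5-dimethoxy-3-[3-methyl-3-(triethylsilyloxy)butyl]phenyl}-4,4,5,5-tetramethyl-1,3,2-dioxaborolane | COc1cc(B2OC(C)(C)C(C)(C)O2)c(O[Si](C)(C)C(C)(C)C)c(CCC(C)(C)O[Si](CC)(CC)CC)c1OC | intermediate
12 | kojic acid (5-hydroxy-2-(hydroxymethyl)-4H-pyran-4-one) | OCc1cc(=O)c(O)co1 | starting material
13 | 6-(hydroxymethyl)-4-oxo-4H-pyran-3-yl trifluoromethanesulfonate | OCc1cc(=O)c(OS(=O)(=O)C(F)(F)F)co1 | intermediate
14 | 5-{2-(tert-butyldimethylsilyloxy)-4,5-dimethoxy-3-[3-methyl-3-(triethylsilyloxy)butyl]phenyl}-2-(hydroxymethyl)-4H-pyran-4-one | OCc1cc(=O)c(-c2cc(OC)c(OC)c(CCC(C)(C)O[Si](CC)(CC)CC)c2O[Si](C)(C)C(C)(C)C)co1 | intermediate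
15 | 5-{2-(tert-butyldimethylsilyloxy)-4,5-dimethoxy-3-[3-methyl-3-(triethylsilyloxy)butyl]phenyl}-4-oxo-4H-pyran-2-carbaldehyde | O=Cc1cc(=O)c(-c2cc(OC)c(OC)c(CCC(C)(C)O[Si](CC)(CC)CC)c2O[Si](C)(C)C(C)(C)C)co1 | intermediate
16 | 5-{2-(tert-butyldimethylsilyloxy)-4,5-dimethoxy-3-[3-methyl-3-(triethylsilyloxy)butyl]phenyl}-4-oxo-4H-pyran-2-carboxylic acid | OC(=O)c1cc(=O)c(-c2cc(OC)c(OC)c(CCC(C)(C)O[Si](CC)(CC)CC)c2O[Si](C)(C)C(C)(C)C)co1 | intermediate
17 | 5-{2-(tert-butyldimethylsilyloxy)-4,5-dimethoxy-3-[3-methyl-3-(triethylsilyloxy)butyl]phenyl}-4-oxo-4H-pyran-2-carbonyl chloride | ClC(=O)c1cc(=O)c(-c2cc(OC)c(OC)c(CCC(C)(C)O[Si](CC)(CC)CC)c2O[Si](C)(C)C(C)(C)C)co1 | intermediate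
18 | 5-{2-(tert-butyldimethylsilyloxy)-4,5-dimethoxy-3-[3-methyl-3-(triethylsilyloxy)butyl]phenyl}-2-(diazoacetyl)-4H-pyran-4-one | [N-]=[N+]=CC(=O)c1cc(=O)c(-c2cc(OC)c(OC)c(CCC(C)(C)O[Si](CC)(CC)CC)c2O[Si](C)(C)C(C)(C)C)co1 | intermediate
19 | (triisopropylsilyloxy)acetylene | C#CO[Si](C(C)C)(C(C)C)C(C)C | starting material
20 | 2-(5-Ar-4-oxo-4H-pyran-2-yl)ethenone (the pyranonylketene) | O=C=Cc1cc(=O)c(-c2cc(OC)c(OC)c(CCC(C)(C)O[Si](CC)(CC)CC)c2O[Si](C)(C)C(C)(C)C)co1 | intermediate
21 | 4-(5-Ar-4-oxo-4H-pyran-2-yl)-3-(triisopropylsilyloxy)cyclobut-2-en-1-one (racemic) | O=C1C=C(O[Si](C(C)C)(C(C)C)C(C)C)C1c1cc(=O)c(-c2cc(OC)c(OC)c(CCC(C)(C)O[Si](CC)(CC)CC)c2O[Si](C)(C)C(C)(C)C)co1 | intermediate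
22 | (3E)-4-(5-Ar-4-oxo-4H-pyran-2-yl)-3-(triisopropylsilyloxy)buta-1,3-dien-1-one (ketene arm and pyranone cis across C7=C8) | O=C=C/C(O[Si](C(C)C)(C(C)C)C(C)C)=C\c1cc(=O)c(-c2cc(OC)c(OC)c(CCC(C)(C)O[Si](CC)(CC)CC)c2O[Si](C)(C)C(C)(C)C)co1 | intermediate
23 | 3-Ar-7-(triisopropylsilyloxy)-4aH-chromene-4,5-dione (racemic keto tautomer of 24) | O=C1C=C(O[Si](C(C)C)(C(C)C)C(C)C)C=C2OC=C(c3cc(OC)c(OC)c(CCC(C)(C)O[Si](CC)(CC)CC)c3O[Si](C)(C)C(C)(C)C)C(=O)C12 | intermediate
24 | 2'-(tert-butyldimethylsilyloxy)-5-hydroxy-4',5'-dimethoxy-3'-[3-methyl-3-(triethylsilyloxy)butyl]-7-(triisopropylsilyloxy)isoflavone | COc1cc(-c2coc3cc(O[Si](C(C)C)(C(C)C)C(C)C)cc(O)c3c2=O)c(O[Si](C)(C)C(C)(C)C)c(CCC(C)(C)O[Si](CC)(CC)CC)c1OC | intermediate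
25 | 5,7-dihydroxy-3-[2-hydroxy-3-(3-hydroxy-3-methylbutyl)-4,5-dimethoxyphenyl]-4H-chromen-4-one (no stereocentre) | COc1cc(-c2coc3cc(O)cc(O)c3c2=O)c(O)c(CCC(C)(C)O)c1OC | target

**Step count and risks**

Total step count: 14. Longest linear sequence: 13 steps (steps 1–8 and 10–14, from 3,4-dimethoxyphenol); step 9 is the one-step side branch from kojic acid.

Steps most likely to fail:

Step 13. What may go wrong: the carbene or ketene formed on irradiation is diverted (insertion, ketene dimerisation, acylation of the newly formed phenol), or the aryl-pyranone chromophore reacts on its own, so that ring A does not close cleanly. The fallback brings ring A in ready-made by known isoflavone chemistry and sets out from boronate 11. Commercial 1-[2,4-bis(benzyloxy)-6-hydroxyphenyl]ethanone is condensed with Me2NCH(OMe)2 (neat, 95 °C) to the enaminone (E)-1-[2,4-bis(benzyloxy)-6-hydroxyphenyl]-3-(dimethylamino)prop-2-en-1-one F1. Iodine in MeOH/CHCl3 at rt should cyclise it to 5,7-bis(benzyloxy)-3-iodo-4H-chromen-4-one F2. Suzuki–Miyaura coupling of F2 with 11 (Pd(dppf)Cl2, K3PO4, dioxane/H2O, 70 °C) should give 5,7-bis(benzyloxy)-2'-(tert-butyldimethylsilyloxy)-4',5'-dimethoxy-3'-[3-methyl-3-(triethylsilyloxy)butyl]isoflavone F3. Hydrogenolysis (H2, Pd/C (palladium on carbon), EtOAc, rt, stopped after two equivalents) should free the ring A hydroxyls to give 2'-(tert-butyldimethylsilyloxy)-5,7-dihydroxy-4',5'-dimethoxy-3'-[3-methyl-3-(triethylsilyloxy)butyl]isoflavone F4. Bu4NF as in step 14 then comes back to the route at target 25.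

Step 12. What may go wrong: diazomethane adds as a 1,3-dipole across the doubly activated C2=C3 bond of the acylpyranone, or the acid chloride decomposes, faster than C-acylation takes place. The fallback uses diazo transfer instead of diazomethane and sets out from acid 16. Amide coupling with MeNHOMe·HCl (EDC·HCl, i-Pr2NEt, CH2Cl2) should give 5-Ar-N-methoxy-N-methyl-4-oxo-4H-pyran-2-carboxamide F5. MeMgBr (THF, −78 °C) should give the methyl ketone 2-acetyl-5-Ar-4H-pyran-4-one F6. Deprotonation with LiN(SiMe3)2 (THF, −78 °C) and acylation with 2,2,2-trifluoroethyl trifluoroacetate should give the diketone 4,4,4-trifluoro-1-(5-Ar-4-oxo-4H-pyran-2-yl)butane-1,3-dione F7. Without purification, F7 is treated with MsN3, Et3N and H2O in MeCN (detrifluoroacetylative diazo transfer) and comes back to the route at diazo ketone 18.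

Step 10. What may go wrong: protodeboronation of the electron-rich ortho-siloxy boronate and hydrolysis of the enol triflate outrun transmetalation in the aqueous base. The fallback changes the electrophile to the ester oxidation level, which is more electron-poor, has no free hydroxyl and can be coupled without water; it also makes step 11 unnecessary. It sets out from boronate 11. Commercial comenic acid is esterified (MeOH, H2SO4, reflux) to methyl 5-hydroxy-4-oxo-4H-pyran-2-carboxylate F8 and triflated (PhNTf2, Et3N, CH2Cl2) to methyl 4-oxo-5-(trifluoromethylsulfonyloxy)-4H-pyran-2-carboxylate F9. Coupling of F9 with 11 (Pd(OAc)2, SPhos, anhydrous K3PO4, toluene, 60 °C) should give methyl 5-Ar-4-oxo-4H-pyran-2-carboxylate F10. Neutral ester cleavage with Me3SnOH (ClCH2CH2Cl, 70 °C) comes back to the route at acid 16.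

Further compounds
F1 | step 13 | (E)-1-[2,4-bis(benzyloxy)-6-hydroxyphenyl]-3-(dimethylamino)prop-2-en-1-one | CN(C)/C=C/C(=O)c1c(O)cc(OCc2ccccc2)cc1OCc1ccccc1
F2 | step 13 | 5,7-bis(benzyloxy)-3-iodo-4H-chromen-4-one | O=c1c(I)coc2cc(OCc3ccccc3)cc(OCc3ccccc3)c12
F3 | step 13 | 5,7-bis(benzyloxy)-2'-(tert-butyldimethylsilyloxy)-4',5'-dimethoxy-3'-[3-methyl-3-(triethylsilyloxy)butyl]isoflavone | COc1cc(-c2coc3cc(OCc4ccccc4)cc(OCc4ccccc4)c3c2=O)c(O[Si](C)(C)C(C)(C)C)c(CCC(C)(C)O[Si](CC)(CC)CC)c1OC
F4 | step 13 | 2'-(tert-butyldimethylsilyloxy)-5,7-dihydroxy-4',5'-dimethoxy-3'-[3-methyl-3-(triethylsilyloxy)butyl]isoflavone | COc1cc(-c2coc3cc(O)cc(O)c3c2=O)c(O[Si](C)(C)C(C)(C)C)c(CCC(C)(C)O[Si](CC)(CC)CC)c1OC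
F5 | step 12 | 5-Ar-N-methoxy-N-methyl-4-oxo-4H-pyran-2-carboxamide | CON(C)C(=O)c1cc(=O)c(-c2cc(OC)c(OC)c(CCC(C)(C)O[Si](CC)(CC)CC)c2O[Si](C)(C)C(C)(C)C)co1
F6 | step 12 | 2-acetyl-5-Ar-4H-pyran-4-one | CC(=O)c1cc(=O)c(-c2cc(OC)c(OC)c(CCC(C)(C)O[Si](CC)(CC)CC)c2O[Si](C)(C)C(C)(C)C)co1
F7 | step 12 | 4,4,4-trifluoro-1-(5-Ar-4-oxo-4H-pyran-2-yl)butane-1,3-dione | O=C(CC(=O)C(F)(F)F)c1cc(=O)c(-c2cc(OC)c(OC)c(CCC(C)(C)O[Si](CC)(CC)CC)c2O[Si](C)(C)C(C)(C)C)co1
F8 | step 10 | methyl 5-hydroxy-4-oxo-4H-pyran-2-carboxylate | COC(=O)c1cc(=O)c(O)co1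
F9 | step 10 | methyl 4-oxo-5-(trifluoromethylsulfonyloxy)-4H-pyran-2-carboxylate | COC(=O)c1cc(=O)c(OS(=O)(=O)C(F)(F)F)co1
F10 | step 10 | methyl 5-Ar-4-oxo-4H-pyran-2-carboxylate | COC(=O)c1cc(=O)c(-c2cc(OC)c(OC)c(CCC(C)(C)O[Si](CC)(CC)CC)c2O[Si](C)(C)C(C)(C)C)co1
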